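All constants come from no measurement; what happens was integrated by code.

At the start of both flasks, I reckoned, 677 units of free monomer entered chains for each chain born; I call this figure units per new chain, the kinetic chain length counted for two joined radicals.

- epsilon: free monomer 2.0 M; initiator 2 mol%; time 30 h
- theta: free monomer 2.0 M; initiator 2 mol%; time 10 h

    free monomer + growing radical → monomer in chains + growing radical, rate k1*[growing radical]*[free monomer] (k1 = 9.35 × 10⁵ M⁻¹ h⁻¹)
    free monomer + initiating radical → growing radical + monomer in chains (k2 = 4.56 × 10⁶ M⁻¹ h⁻¹)
    2 growing radical → dead chain (k3 = 5 × 10⁶ M⁻¹ s⁻¹)
    initiator → 2 initiating radical (k4 = 0.0106 h⁻¹)

1. which of the two ends with the longer chains by the average number of monomer units in a chain (living and dead chains, two that joined counted as one) ("neither" if they lie within 10%) (epsilon / theta / neither)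
2. average number of monomer units in a chain (living and dead chains, two that joined counted as one) at the end, epsilon
3. average number of monomer units in a chain (living and dead chains, two that joined counted as one) at the end, theta

- two of one species on the left: rate k times its square, two consumed each time
- the average divides the monomer in chains by the number of chains, living and dead together; two radicals that join make one chain
- run time (epsilon): 30 h

I divided the rate at which free monomer enters chains by the rate at which chains are born, so that time dropped out. I held growing radical at 1.53 × 10⁻⁷ M, where initiator breaks as fast as radical pairs join, and this gave free monomer a time of 6.97 h. I took each initiator that broke to give two radicals and so one chain, which gave a birth time of 94.3 h, far longer than the monomer time. Units per new chain is the charge ratio, 50.0, times the birth time over the monomer time.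

With growing radical and initiator both held at their starting levels, my average length was units per new chain times the fraction of free monomer used, divided by the run time in monomer times. Epsilon ran 4.31 monomer times and theta 1.44. So in this reckoning epsilon bore 3.00 times the chains of theta but used 1.29 times the monomer. I reckoned 155 for epsilon and 359 for theta, so theta's chains were the longer.

The forecast, above mine at 180 for epsilon and 374 for theta, concluded: “Theta ends with longer chains.”

The simulation gave theta the longer chains, with 181 in epsilon and 375 in theta, above my 155 and 359. In epsilon, half of the monomer-adding turnover up to 30 h was done by 4.71 h, but half of the chain-starting turnover up to then took until 13.8 h, and the final average in epsilon stood at 26.7% of units per new chain, the final average in theta at 55.4%. For a flask like epsilon with 5 mol% of initiator, I reckoned units per new chain at 428 and the average length at 62.8, and the simulation of that flask gave 83.4.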